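Feature: ring A is a benzene with oxygen at C1, C3 and C5 (one ether O, two OH). Its ether oxygen sits on C1 of ring B, between the oxygens at C2 and C6 of ring B. This crowded aryl–O bond is not made by coupling; ring A is grown on the oxygen instead.
Disconnection 1: global dealkylation (eight OMe, one OEt). Ring A is then cut into the O–C≡CH unit of a ring B ethynyl ether (ring A C1, C2) and the four carbons of 3-ethoxycyclobut-2-en-1-one (ring A C3–C6), a vinylketene/alkyne benzannulation.
Disconnection 2: the ethynyl ether comes from the ring B phenol by O-dichlorovinylation with trichloroethylene and elimination with n-BuLi.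
Disconnection 3: the B–C ether is made at the unhindered C4 of ring B by copper catalysis. The C–D biaryl is made by Negishi coupling, with a formyl group on ring C as latent phenol (Baeyer–Villiger).
Ring order: rings B, C and D are bought as arenes and joined D–C, then C–B. Ring A is the only ring formed, and it is formed last.

Key step: step 9

Assumption: 3-ethoxycyclobut-2-en-1-one is taken as a catalogue building block; ring D is symmetric, so the C–D axis is not stereogenic and the target has no stereochemical element.
Abbreviation: ArO– is the 4-[(2,2',4,4',6,6'-hexamethoxybiphenyl-3-yl)oxy]-2,6-dimethoxyphenoxy group (permethylated rings B–C–D, bound through the ring B C1 oxygen).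

Step 1
Reactants: 1 2,4,6-trimethoxybenzaldehyde
Product: 2 3-bromo-2,4,6-trimethoxybenzaldehyde
Conditions: NBS (1.0 equiv), MeCN, 0 °C to rt
Reagents that add atoms: N-bromosuccinimide, O=C1CCC(=O)N1Br
Why: Electrophilic aromatic bromination: the free positions C3 and C5 are equivalent and each is activated by three methoxy groups, while the bromine and the formyl group of 2 slow a second substitution enough for one equivalent of NBS to stop at the monobromide.

Step 2
Reactants: 2 3-bromo-2,4,6-trimethoxybenzaldehyde; 3 1,3,5-trimethoxybenzene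
Product: 6 2,2',4,4',6,6'-hexamethoxybiphenyl-3-carbaldehyde, via 2,4,6-trimethoxyphenyllithium 4 (not isolated), via (2,4,6-trimethoxyphenyl)zinc chloride 5 (not isolated)
Conditions: 3, n-BuLi, THF, 0 °C to rt; ZnCl2, THF, 0 °C; then 2, Pd2(dba)3 (2 mol %), RuPhos (8 mol %), THF, 70 °C
Reagents that add atoms: none
Why: Directed ortho-lithiation of 3 between two methoxy groups, transmetalation to zinc and Negishi coupling: the bulky electron-rich biarylphosphine is a known answer to tetra-ortho-substituted biaryls, the arylzinc needs neither base nor water and so cannot be lost by protodemetalation as the corresponding boronic acid would be, and it is too mild to add to the hindered, donor-deactivated aldehyde.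

Step 3
Reactants: 6 2,2',4,4',6,6'-hexamethoxybiphenyl-3-carbaldehyde
Product: 8 2,2',4,4',6,6'-hexamethoxybiphenyl-3-ol, via aryl formate 7 (not isolated)
Conditions: mCPBA (1.2 equiv), CH2Cl2, 0 °C to rt; aq. Na2SO3/NaHCO3 wash; then K2CO3 (cat.), MeOH, rt, Ar
Reagents that add atoms: 3-chloroperbenzoic acid, OOC(=O)c1cccc(Cl)c1
Why: Baeyer–Villiger oxidation in its Dakin-like sense: the very electron-rich aryl group migrates in preference to hydrogen, the phenol stays masked as formate 7 until the peracid has been washed out, and catalytic methanolysis then frees it, so an oxidation-prone free 4-methoxyphenol never has to be brominated or cross-coupled.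

Step 4
Reactants: 9 4-bromo-2,6-dimethoxyphenol
Product: 10 2-(benzyloxy)-5-bromo-1,3-dimethoxybenzene
Conditions: BnBr, K2CO3, DMF, rt
Reagents that add atoms: benzyl bromide, BrCc1ccccc1
Why: Williamson ether synthesis; benzyl survives the basic copper coupling and is later removed by hydrogenolysis without touching the methyl ethers.

Step 5
Reactants: 8 2,2',4,4',6,6'-hexamethoxybiphenyl-3-ol; 10 2-(benzyloxy)-5-bromo-1,3-dimethoxybenzene
Product: 11 3-[4-(benzyloxy)-3,5-dimethoxyphenoxy]-2,2',4,4',6,6'-hexamethoxybiphenyl
Conditions: CuI (10 mol %), picolinic acid (20 mol %), K3PO4 (2 equiv), DMSO, 100 °C, Ar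
Reagents that add atoms: none
Why: Ligand-accelerated Ullmann diaryl ether synthesis: the CuI/picolinic acid system is established for di-ortho-substituted phenols and unactivated aryl bromides, and the C–Br carbon of 10 has hydrogen at both ortho positions, so only the nucleophile is hindered.

Step 6
Reactants: 11 3-[4-(benzyloxy)-3,5-dimethoxyphenoxy]-2,2',4,4',6,6'-hexamethoxybiphenyl
Product: 12 4-[(2,2',4,4',6,6'-hexamethoxybiphenyl-3-yl)oxy]-2,6-dimethoxyphenol (ArOH)
Conditions: H2 (1 atm), Pd/C (10 %), EtOAc–EtOH, rt
Reagents that add atoms: none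
Why: Catalytic hydrogenolysis of the benzylic C–O bond; aryl methyl ethers, the diaryl ether and the biaryl are inert to H2 over Pd/C at room temperature.

Step 7
Reactants: 12 ArOH; 13 trichloroethylene
Product: 15 (E)-1,2-dichlorovinyl ether ArO–C(Cl)=CHCl, via dichloroacetylene 14 (not isolated)
Conditions: 13 (1.5 equiv), K2CO3 (2 equiv), DMF, 70 °C, Ar, closed flask
Reagents that add atoms: none
Why: Base-mediated O-dichlorovinylation: K2CO3 dehydrochlorinates 13 to dichloroacetylene 14, the phenoxide adds to this slim linear electrophile despite its two ortho methoxy groups, and anti addition of O and H across the triple bond sets the E geometry.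

Step 8
Reactants: 15 ArO–C(Cl)=CHCl
Product: 18 3-[4-(ethynyloxy)-3,5-dimethoxyphenoxy]-2,2',4,4',6,6'-hexamethoxybiphenyl (ArO–C≡CH), via chloroethynyl ether 16 (not isolated), via lithium acetylide 17 (not isolated)
Conditions: n-BuLi (2.5 equiv), THF, −78 to −40 °C; H2O, −78 to 0 °C; 18 kept cold in toluene and used at once
Reagents that add atoms: none
Why: Elimination/halogen–lithium exchange route to terminal ynol ethers: the first n-BuLi removes HCl to give 16, the second exchanges the alkynyl chlorine for lithium, and water protonates acetylide 17, the same quench undoing any adventitious aryl lithiation.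

Step 9
Reactants: 18 ArO–C≡CH; 19 3-ethoxycyclobut-2-en-1-one
Product: 24 3-ethoxy-5-{4-[(2,2',4,4',6,6'-hexamethoxybiphenyl-3-yl)oxy]-2,6-dimethoxyphenoxy}phenol, via vinylketene 20 (not isolated), via vinylcyclobutenone 21 (not isolated), via dienylketene 22 (not isolated), via cyclohexadienone 23 (not isolated)
Conditions: 19 (2.5 equiv, two portions), toluene, sealed tube, 110 °C, then 140 °C; then K2CO3 (cat.), MeOH, rt
Reagents that add atoms: none
Why: Heat opens 19 by 4π electrocyclic ring opening to vinylketene 20, whose ketene C=C adds to the electron-rich triple bond of 18 in a [2+2] cycloaddition to give vinylcyclobutenone 21, and a second 4π opening delivers dienylketene 22. Ring A is then closed by 6π electrocyclisation of 22, which bonds the ketene carbon to the terminal CH2 of the ethoxyvinyl arm and gives cyclohexadienone 23; this tautomerises irreversibly to phenol 24. This is the Danheiser benzannulation, established for cyclobutenones and alkynyl ethers, and 18 belongs to that alkyne class. The one selectivity needed is the orientation of the [2+2] step: oxygen donation makes the terminal CH of 18 the nucleophilic carbon, it attacks the electrophilic ketene carbonyl carbon, and the aryloxy carbon therefore ends meta to both the new OH and OEt; a competing [4+2] addition of 20 of the same polarity would give the same 1,3,5 pattern. No stereocentre survives (the one in 21 is racemic and is lost on ring opening), and 18 has no β-hydrogen on its oxygen substituent, so the retro-ene loss of ketene that limits alkyl ynol ethers at this temperature is not open to it. Excess 19 is used because 24 can be O-acylated by 20, and the closing methanolysis returns such esters to 24.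

Step 10
Reactants: 24 3-aryloxy-5-ethoxyphenol from step 9
Product: 25 3-[4-(3,5-dihydroxyphenoxy)-3,5-dihydroxyphenoxy]biphenyl-2,2',4,4',6,6'-hexol (target CNP0248644.0)
Conditions: BBr3 (20 equiv), CH2Cl2, −78 °C to rt; H2O, 0 °C; degassed solvents, Ar
Reagents that add atoms: none
Why: Lewis acid mediated cleavage of aryl alkyl ethers: boron binds each alkyl-bearing oxygen and bromide attacks the sp3 carbon in SN2 fashion, so the eight methyl and one ethyl C–O bonds break, while the two diaryl ether links and the biaryl bond offer no sp3 carbon and stay intact.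

Compound list
1 | 2,4,6-trimethoxybenzaldehyde | COc1cc(OC)c(C=O)c(OC)c1 | starting material
2 | 3-bromo-2,4,6-trimethoxybenzaldehyde | COc1cc(OC)c(C=O)c(OC)c1Br | intermediate
3 | 1,3,5-trimethoxybenzene | COc1cc(OC)cc(OC)c1 | starting material
4 | 2,4,6-trimethoxyphenyllithium (not isolated) | [Li]c1c(OC)cc(OC)cc1OC | intermediate
5 | (2,4,6-trimethoxyphenyl)zinc chloride (not isolated) | Cl[Zn]c1c(OC)cc(OC)cc1OC | intermediate
6 | 2,2',4,4',6,6'-hexamethoxybiphenyl-3-carbaldehyde | COc1cc(OC)c(-c2c(OC)cc(OC)c(C=O)c2OC)c(OC)c1 | intermediate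
7 | 2,2',4,4',6,6'-hexamethoxybiphenyl-3-yl formate (not isolated) | COc1cc(OC)c(-c2c(OC)cc(OC)c(OC=O)c2OC)c(OC)c1 | intermediate
8 | 2,2',4,4',6,6'-hexamethoxybiphenyl-3-ol | COc1cc(OC)c(-c2c(OC)cc(OC)c(O)c2OC)c(OC)c1 | intermediate
9 | 4-bromo-2,6-dimethoxyphenol | COc1cc(Br)cc(OC)c1O | starting material
10 | 2-(benzyloxy)-5-bromo-1,3-dimethoxybenzene | COc1cc(Br)cc(OC)c1OCc1ccccc1 | intermediate
11 | 3-[4-(benzyloxy)-3,5-dimethoxyphenoxy]-2,2',4,4',6,6'-hexamethoxybiphenyl | COc1cc(Oc2c(OC)cc(OC)c(-c3c(OC)cc(OC)cc3OC)c2OC)cc(OC)c1OCc1ccccc1 | intermediate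
12 | 4-[(2,2',4,4',6,6'-hexamethoxybiphenyl-3-yl)oxy]-2,6-dimethoxyphenol (ArOH) | Oc1c(OC)cc(Oc2c(OC)cc(OC)c(-c3c(OC)cc(OC)cc3OC)c2OC)cc1OC | intermediate
13 | trichloroethylene | ClC=C(Cl)Cl | starting material
14 | dichloroacetylene (not isolated) | ClC#CCl | intermediate
15 | (E)-1,2-dichlorovinyl ether of 12 | Cl/C=C(Cl)\Oc1c(OC)cc(Oc2c(OC)cc(OC)c(-c3c(OC)cc(OC)cc3OC)c2OC)cc1OC | intermediate
16 | chloroethynyl ether of 12 (not isolated) | ClC#COc1c(OC)cc(Oc2c(OC)cc(OC)c(-c3c(OC)cc(OC)cc3OC)c2OC)cc1OC | intermediate
17 | lithium acetylide ArO–C≡C–Li (not isolated) | [Li]C#COc1c(OC)cc(Oc2c(OC)cc(OC)c(-c3c(OC)cc(OC)cc3OC)c2OC)cc1OC | intermediate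
18 | ethynyl ether of 12, 3-[4-(ethynyloxy)-3,5-dimethoxyphenoxy]-2,2',4,4',6,6'-hexamethoxybiphenyl | C#COc1c(OC)cc(Oc2c(OC)cc(OC)c(-c3c(OC)cc(OC)cc3OC)c2OC)cc1OC | intermediate
19 | 3-ethoxycyclobut-2-en-1-one | CCOC1=CC(=O)C1 | starting material
20 | 3-ethoxybuta-1,3-dien-1-one, the vinylketene (not isolated) | C=C(OCC)C=C=O | intermediate
21 | 3-(ArO)-4-(1-ethoxyvinyl)cyclobut-2-en-1-one, racemic (not isolated) | O=C1C=C(Oc2c(OC)cc(Oc3c(OC)cc(OC)c(-c4c(OC)cc(OC)cc4OC)c3OC)cc2OC)C1C(=C)OCC | intermediate
22 | (3E)-3-(ArO)-5-ethoxyhexa-1,3,5-trien-1-one, ketene and ethoxyvinyl arms cis on the central C=C (not isolated) | O=C=C/C(Oc1c(OC)cc(Oc2c(OC)cc(OC)c(-c3c(OC)cc(OC)cc3OC)c2OC)cc1OC)=C\C(=C)OCC | intermediate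
23 | 3-(ArO)-5-ethoxycyclohexa-2,4-dien-1-one (not isolated) | O=C1C=C(Oc2c(OC)cc(Oc3c(OC)cc(OC)c(-c4c(OC)cc(OC)cc4OC)c3OC)cc2OC)C=C(OCC)C1 | intermediate
24 | 3-ethoxy-5-(ArO)phenol | CCOc1cc(O)cc(Oc2c(OC)cc(Oc3c(OC)cc(OC)c(-c4c(OC)cc(OC)cc4OC)c3OC)cc2OC)c1 | intermediate
25 | 3-[4-(3,5-dihydroxyphenoxy)-3,5-dihydroxyphenoxy]biphenyl-2,2',4,4',6,6'-hexol | Oc1cc(O)cc(Oc2c(O)cc(Oc3c(O)cc(O)c(-c4c(O)cc(O)cc4O)c3O)cc2O)c1 | target

Total step count: 10
Longest linear sequence: 9 steps (1 → 2 → 6 → 8 → 11 → 12 → 15 → 18 → 24 → 25); step 4 is the side branch.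

Steps most likely to fail

Step 9. The aryl ynol ether is less nucleophilic than an alkyl one. Thermal oligomerisation of the terminal alkyne and dimerisation or re-closure of the vinylketene may therefore outrun the [2+2] capture. The fallback gives up ring construction and makes the A–B ether by aryl–O coupling. It sets out from phenol 12, which is coupled with 1-iodo-3,5-dimethoxybenzene (CuI, picolinic acid, K3PO4, DMSO, 110 °C, the ligand system of step 5 for hindered phenols) to give the nonamethyl ether F1. Cleavage of all nine methyl ethers with BBr3 (CH2Cl2, −78 °C to rt, then water) brings it back to the route at target 25.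

Step 2. Transmetalation and reductive elimination may be slow at a palladium centre that has to carry two di-ortho-methoxy aryl groups. Reduction of the C–Br bond and homocoupling of the zinc reagent could then overtake cross-coupling. The fallback forms the hindered bond symmetrically and desymmetrises afterwards. It sets out from 3, which is lithiated to 4 as before and coupled oxidatively with FeCl3 (THF, −78 °C to rt) to 2,2',4,4',6,6'-hexamethoxybiphenyl F2. Vilsmeier–Haack formylation with a slight deficit of POCl3/DMF gives the aryl iminium chloride F3, and aqueous hydrolysis of this salt rejoins the route at aldehyde 6. All four free positions of F2 are equivalent, so only over-formylation has to be held back, and unreacted F2 is recycled.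

Step 5. C–O bond formation between a chelating, di-ortho-methoxy phenoxide and an electron-rich bromide may be sluggish. The phenoxide may also oxidise slowly during long heating. The fallback replaces copper catalysis by nucleophilic aromatic substitution and replaces the benzyl ether by a latent phenol. It sets out from 8, which displaces the sterically open para fluorine of 2,4,6-trifluorobenzaldehyde (K2CO3, DMF, rt to 50 °C) to give 4-aryloxy-2,6-difluorobenzaldehyde F4. Excess NaOMe (DMF–MeOH, 70 °C) exchanges both ortho fluorines, which the formyl group activates, to give 4-aryloxy-2,6-dimethoxybenzaldehyde F5. Baeyer–Villiger oxidation with mCPBA gives the aryl formate F6, and catalytic K2CO3 in MeOH cleaves it, coming back to the route at phenol 12.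

Further compounds
F1 | step 9 | 3-[4-(3,5-dimethoxyphenoxy)-3,5-dimethoxyphenoxy]-2,2',4,4',6,6'-hexamethoxybiphenyl (nonamethyl ether) | COc1cc(OC)cc(Oc2c(OC)cc(Oc3c(OC)cc(OC)c(-c4c(OC)cc(OC)cc4OC)c3OC)cc2OC)c1
F2 | step 2 | 2,2',4,4',6,6'-hexamethoxybiphenyl | COc1cc(OC)c(-c2c(OC)cc(OC)cc2OC)c(OC)c1
F3 | step 2 | N,N-dimethyl(2,2',4,4',6,6'-hexamethoxybiphenyl-3-yl)methaniminium chloride | C[N+](C)=Cc1c(OC)cc(OC)c(-c2c(OC)cc(OC)cc2OC)c1OC.[Cl-]
F4 | step 5 | 2,6-difluoro-4-[(2,2',4,4',6,6'-hexamethoxybiphenyl-3-yl)oxy]benzaldehyde | O=Cc1c(F)cc(Oc2c(OC)cc(OC)c(-c3c(OC)cc(OC)cc3OC)c2OC)cc1F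
F5 | step 5 | 4-[(2,2',4,4',6,6'-hexamethoxybiphenyl-3-yl)oxy]-2,6-dimethoxybenzaldehyde | O=Cc1c(OC)cc(Oc2c(OC)cc(OC)c(-c3c(OC)cc(OC)cc3OC)c2OC)cc1OC
F6 | step 5 | 4-[(2,2',4,4',6,6'-hexamethoxybiphenyl-3-yl)oxy]-2,6-dimethoxyphenyl formate | O=COc1c(OC)cc(Oc2c(OC)cc(OC)c(-c3c(OC)cc(OC)cc3OC)c2OC)cc1OC
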